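**Plan**
- Retrosynthesis: the CH2OH group of the dimethoxyphenyl ring goes back to a methyl ester and the two OMe groups to phenols. That ring (C1' ether carbon, C2' carrying the one-carbon group, oxygens at C4' and C6', meta to each other) is then opened at C1'–C2'.
- This unfolds the ring to a 7-aryloxy-2,4,6-trioxoheptanoate: C7 = C1', the C2 ketone = C2', the ester carbon C1 = the later CH2OH carbon, and the C4/C6 carbonyls = the two ring oxygens.
- The chain is cut at C5–C6 (aryloxyacetic Weinreb amide plus the dianion of methyl 2,4-dioxopentanoate). The two O–CH2 bonds on the benzoate ring are cut last.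
- Forward: the benzoate ring is bought and monoprenylated; the future diaryl-ether oxygen is alkylated at a primary carbon; the chain is completed by dianion acylation; the second ring arises by aldol aromatisation; O-methylation and selective ester reduction finish the route.
- Stereochemistry: the target has no stereocentre and no stereogenic double bond. The two sp3 centres of the aldol intermediate are lost on aromatisation.

Key step: step 4

Remark: compound 8 is drawn as the all-keto tautomer although it should exist mainly as enol forms; LDA is taken as a commercial solution.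

**Step 1**
Reactants: 1 methyl 2,6-dihydroxy-4-methylbenzoate; 2 prenyl bromide (1-bromo-3-methylbut-2-ene)
Product: 3 methyl 2-hydroxy-4-methyl-6-(3-methylbut-2-enyloxy)benzoate
Conditions: 2 (1.05 equiv), K2CO3 (1.1 equiv), acetone, rt
Reagents that add atoms: none
Why: Williamson ether synthesis in which the two phenols of 1 are equivalent and, after the first alkylation, the remaining phenol is held in a hydrogen bond to the ester carbonyl and is less nucleophilic, so one equivalent of halide with mild carbonate should stop at the monoether.

**Step 2**
Reactants: 3 methyl 2-hydroxy-4-methyl-6-(3-methylbut-2-enyloxy)benzoate; 4 2-chloro-N-methoxy-N-methylacetamide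
Product: 5 methyl 2-{2-[methoxy(methyl)amino]-2-oxoethoxy}-4-methyl-6-(3-methylbut-2-enyloxy)benzoate
Conditions: 4 (1.3 equiv), K2CO3 (2 equiv), KI (10 mol %), DMF, 60 °C
Reagents that add atoms: none
Why: Williamson alkylation of the hydrogen-bonded phenoxide by an α-halo amide activated through in situ iodide exchange (Finkelstein), under a base too weak to enolise the amide, so the neighbouring ester should stay untouched and the ether oxygen is fixed to a primary carbon.

**Step 3**
Reactants: 5 methyl 2-{2-[methoxy(methyl)amino]-2-oxoethoxy}-4-methyl-6-(3-methylbut-2-enyloxy)benzoate; 6 methyl 2,4-dioxopentanoate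
Product: 8 methyl 7-[2-(methoxycarbonyl)-5-methyl-3-(3-methylbut-2-enyloxy)phenoxy]-2,4,6-trioxoheptanoate, via dilithium dianion of methyl 2,4-dioxopentanoate 7 (not isolated)
Conditions: 6 (2.0 equiv), LDA (4.0 equiv), THF, −78 → −40 °C; then 5, −78 → −20 °C; 1 M HCl to pH 4, 0 °C
Reagents that add atoms: none
Why: Claisen-type γ-acylation of a 1,3-dicarbonyl dianion by a Weinreb amide, in which the second deprotonation of 6 can only take place at the terminal methyl group, the α-keto group is masked as its enolate, the amide gives the ketone only at the quench so the product does not consume dianion, and the low temperature should keep proton transfer from the amide methylene and attack on the hindered benzoate slower than C-acylation.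

**Step 4**
Reactants: 8 methyl 7-[2-(methoxycarbonyl)-5-methyl-3-(3-methylbut-2-enyloxy)phenoxy]-2,4,6-trioxoheptanoate
Product: 10 methyl 2-[2-(methoxycarbonyl)-5-methyl-3-(3-methylbut-2-enyloxy)phenoxy]-3,5-dihydroxybenzoate, via cyclic aldol adduct 9 (not isolated)
Conditions: K2CO3 (2 equiv), MeOH, 0 °C → rt; then 1 M HCl to pH 3, 0 °C
Reagents that add atoms: none
Why: In carbonate/methanol the enolised chain of 8 is deprotonated, and enolisation of the C6 carbonyl toward C7, the methylene that carries the aryloxy group, gives a carbon nucleophile that adds to the C2 ketone, the most electrophilic carbonyl of the chain because of its adjacent ester. This forms the C7–C2 bond (C1'–C2' of the new ring) in a 6-(enolendo)-exo-trig aldol closure to 9, which loses water by E1cB elimination and tautomerises at C4 and C6 to the aromatic diphenol 10, an irreversible step that drains the aldol equilibrium. The closest known reaction type is the base-mediated aldol aromatisation of 2,4,6-trioxoheptanoates and of heptane-2,4,6-trione to 3,5-dihydroxybenzoates and orcinol, the laboratory counterpart of polyketide folding. Two sp3 centres appear in 9 without control and both are erased on aromatisation, so no controlling element is needed. The step needs C7 to attack C2 and not the ortho ester of the existing ring (a five-membered Claisen closure to a benzofuran-3-one), and it needs C- rather than O-cyclisation (pyran-4-one formation). These are secured by the higher electrophilicity of the α-keto ester, the shielding of the benzoate by its two ortho oxygen substituents, a mild carbonate base at or below room temperature, the absence of acid during ring closure, and the fact that no other carbon of the chain can reach a carbonyl through a five- or six-membered transition state.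

**Step 5**
Reactants: 10 methyl 2-[2-(methoxycarbonyl)-5-methyl-3-(3-methylbut-2-enyloxy)phenoxy]-3,5-dihydroxybenzoate
Product: 11 methyl 2-[2-(methoxycarbonyl)-5-methyl-3-(3-methylbut-2-enyloxy)phenoxy]-3,5-dimethoxybenzoate
Conditions: MeI (3 equiv), K2CO3 (3 equiv), acetone, 40 °C
Reagents that add atoms: iodomethane, CI
Why: Williamson O-methylation of both phenols under conditions that leave the two esters, the prenyl ether and the diaryl ether untouched and that are routinely used to turn 3,5-dihydroxybenzoates into their dimethyl ethers.

**Step 6**
Reactants: 11 methyl 2-[2-(methoxycarbonyl)-5-methyl-3-(3-methylbut-2-enyloxy)phenoxy]-3,5-dimethoxybenzoate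
Product: 12 methyl 2-[2-(hydroxymethyl)-4,6-dimethoxyphenoxy]-4-methyl-6-(3-methylbut-2-enyloxy)benzoate
Conditions: LiBH4 (1.5 equiv), THF, 0 → 40 °C; then 1 M HCl, 0 °C
Reagents that add atoms: none
Why: Chemoselective borohydride reduction of an ester to the primary alcohol, expected to take the ester of the dimethoxy ring, which has one free ortho position, in preference to the other ester, which is flanked by two ortho oxygen substituents and is both shielded and electronically deactivated, while the trisubstituted alkene and the ethers do not react with LiBH4.

**Compound list**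
1 | methyl 2,6-dihydroxy-4-methylbenzoate | COC(=O)c1c(O)cc(C)cc1O | starting material
2 | prenyl bromide (1-bromo-3-methylbut-2-ene) | CC(C)=CCBr | starting material
3 | methyl 2-hydroxy-4-methyl-6-(3-methylbut-2-enyloxy)benzoate | COC(=O)c1c(O)cc(C)cc1OCC=C(C)C | intermediate
4 | 2-chloro-N-methoxy-N-methylacetamide | CON(C)C(=O)CCl | starting material
5 | methyl 2-{2-[methoxy(methyl)amino]-2-oxoethoxy}-4-methyl-6-(3-methylbut-2-enyloxy)benzoate | COC(=O)c1c(OCC(=O)N(C)OC)cc(C)cc1OCC=C(C)C | intermediate
6 | methyl 2,4-dioxopentanoate | COC(=O)C(=O)CC(C)=O | starting material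
7 | dilithium (Z)-1-methoxy-1-oxopenta-2,4-diene-2,4-diolate, the dianion of 6 (formed in the flask, not isolated) | [Li+].[Li+].COC(=O)/C([O-])=C/C([O-])=C | intermediate
8 | methyl 7-[2-(methoxycarbonyl)-5-methyl-3-(3-methylbut-2-enyloxy)phenoxy]-2,4,6-trioxoheptanoate (drawn as triketo tautomer) | COC(=O)C(=O)CC(=O)CC(=O)COc1cc(C)cc(OCC=C(C)C)c1C(=O)OC | intermediate
9 | methyl 1-hydroxy-2-[2-(methoxycarbonyl)-5-methyl-3-(3-methylbut-2-enyloxy)phenoxy]-3,5-dioxocyclohexane-1-carboxylate (aldol adduct, not isolated; both stereocentres unassigned and lost in the same step) | COC(=O)C1(O)CC(=O)CC(=O)C1Oc1cc(C)cc(OCC=C(C)C)c1C(=O)OC | intermediate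
10 | methyl 2-[2-(methoxycarbonyl)-5-methyl-3-(3-methylbut-2-enyloxy)phenoxy]-3,5-dihydroxybenzoate | COC(=O)c1cc(O)cc(O)c1Oc1cc(C)cc(OCC=C(C)C)c1C(=O)OC | intermediate
11 | methyl 2-[2-(methoxycarbonyl)-5-methyl-3-(3-methylbut-2-enyloxy)phenoxy]-3,5-dimethoxybenzoate | COC(=O)c1cc(OC)cc(OC)c1Oc1cc(C)cc(OCC=C(C)C)c1C(=O)OC | intermediate
12 | methyl 2-[2-(hydroxymethyl)-4,6-dimethoxyphenoxy]-4-methyl-6-(3-methylbut-2-enyloxy)benzoate | COC(=O)c1c(OCC=C(C)C)cc(C)cc1Oc1c(CO)cc(OC)cc1OC | target

**Totals**
Total step count: 6. Longest linear sequence: 6 steps (1 → 3 → 5 → 8 → 10 → 11 → 12).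

**Steps most likely to fail**

Step 3. The dianion may transfer a proton from the amide methylene, or condense with itself through its own ester, in place of C-acylation, so that the chain is not assembled. The fallback sets out from 5 and returns at 8, and closes the chain at C2–C3 instead of C5–C6. The lithium enolate of acetone (LDA, THF, −78 °C) is acylated by 5 to give the β-diketone methyl 2-(2,4-dioxopentyloxy)-4-methyl-6-(3-methylbut-2-enyloxy)benzoate F1. Two equivalents of LDA convert this into its dianion, deprotonated at the terminal methyl group, dilithium dianion of the diketone F2. This is added at −78 °C to an excess of dimethyl oxalate, a non-enolisable and very electrophilic acyl donor, and acidic work-up should give 8. No keto ester then has to survive as a dianion.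

Step 4. Ring closure may run through the wrong electrophile (attack of C7 on the ester of the existing ring), through oxygen (pyranone formation), or the chain may be cleaved by retro-Claisen fragmentation before it folds. The fallback sets out from 3 and returns at 11, and makes the diaryl ether bond at the arene without folding a chain. Methyl 3,5-dimethoxybenzoate is brominated with NBS in MeCN to methyl 2-bromo-3,5-dimethoxybenzoate F3. A copper-catalysed Ullmann coupling of 3 with this bromide (CuI, picolinic acid, K3PO4, DMSO, 90 °C) should give 11 directly, ready for the final reduction.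

Step 6. Discrimination between the two esters may be lost, with reduction of both or incomplete reduction of the intended one. The fallback sets out from 11 and returns at 12, and separates the esters by hydrolysis instead of by hydride. LiOH in THF–water at rt should saponify only the less hindered ester to 2-[2-(methoxycarbonyl)-5-methyl-3-(3-methylbut-2-enyloxy)phenoxy]-3,5-dimethoxybenzoic acid F4. This is activated with isobutyl chloroformate and N-methylmorpholine (THF, −15 °C) as the mixed anhydride 2-[2-(methoxycarbonyl)-5-methyl-3-(3-methylbut-2-enyloxy)phenoxy]-3,5-dimethoxybenzoic isobutyl carbonic anhydride F5. NaBH4 in THF–water at 0 °C reduces the anhydride to 12 without touching the hindered methyl ester or the alkene.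

**Further compounds**
F1 | step 3 | methyl 2-(2,4-dioxopentyloxy)-4-methyl-6-(3-methylbut-2-enyloxy)benzoate | COC(=O)c1c(OCC(=O)CC(C)=O)cc(C)cc1OCC=C(C)C
F2 | step 3 | dilithium dianion of the diketone F1 (terminal methyl deprotonated, Z enolate) | [Li+].[Li+].COC(=O)c1c(OC/C([O-])=C/C([O-])=C)cc(C)cc1OCC=C(C)C
F3 | step 4 | methyl 2-bromo-3,5-dimethoxybenzoate | COC(=O)c1cc(OC)cc(OC)c1Br
F4 | step 6 | 2-[2-(methoxycarbonyl)-5-methyl-3-(3-methylbut-2-enyloxy)phenoxy]-3,5-dimethoxybenzoic acid | OC(=O)c1cc(OC)cc(OC)c1Oc1cc(C)cc(OCC=C(C)C)c1C(=O)OC
F5 | step 6 | 2-[2-(methoxycarbonyl)-5-methyl-3-(3-methylbut-2-enyloxy)phenoxy]-3,5-dimethoxybenzoic isobutyl carbonic anhydride | CC(C)COC(=O)OC(=O)c1cc(OC)cc(OC)c1Oc1cc(C)cc(OCC=C(C)C)c1C(=O)OC
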